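**Assumption:** the SMILES is taken as the definition of the target. It places the phenyl-bearing ring carbon between the acyl-bearing and prenyl-bearing carbons, i.e. [(1R,2R,3S)-4-methyl-3-prenyl-2-phenylcyclohex-4-en-1-yl](2,4,6-trihydroxyphenyl)methanone, which is not the usual panduratin connectivity.

## Retrosynthetic overview

1. Aryl ketone C(=O)–Ar bond: photo-Fries rearrangement of the phloroglucinol monoester of the cyclohexene acid.
2. Prenyl group: Wittig on an aldehyde made by Claisen rearrangement of a transposed allylic alcohol (Wharton), which puts the side chain cis to phenyl.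
3. Ring–CO2Me bond: ozonolysis then Ni-electroreductive "dealkenylative" methoxycarbonylation replaces the isopropenyl group of carvone.
4. Phenyl: α′-arylation of (R)-carvone, trans to isopropenyl.
5. Rings: the cyclohexene is the carvone ring throughout (only a transient epoxide is made and opened); both arenes are bought.

## Route

**Step 1**
Reactants: 1 (R)-(−)-carvone; 2 diphenyliodonium triflate
Product: 3 (5R,6R)-2-methyl-6-phenyl-5-(prop-1-en-2-yl)cyclohex-2-en-1-one
Conditions: LDA, THF, −78 °C; then Ph2I+ TfO−, −78 °C → rt
Reagents that add atoms: diphenyliodonium triflate, [O-]S(=O)(=O)C(F)(F)F.c1ccc(cc1)[I+]c1ccccc1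
Why: Enolate α-arylation with a diaryliodonium salt on the kinetic α′-enolate; phenyl enters anti to the C5 isopropenyl group (also the thermodynamic trans isomer), setting C6.

**Step 2**
Reactants: 3; 4 hydrogen peroxide
Product: 5 (1R,3R,4R,6R)-1-methyl-3-phenyl-4-(prop-1-en-2-yl)-7-oxabicyclo[4.1.0]heptan-2-one (epoxide trans to isopropenyl, cis to phenyl)
Conditions: 30% H2O2, aq NaOH, MeOH, 0 °C
Reagents that add atoms: hydrogen peroxide, OO
Why: Weitz–Scheffer nucleophilic epoxidation; hydroperoxide adds axially to C3 anti to the C5 substituent, as with carvone itself.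

**Step 3**
Reactants: 5; 6 methyl chloroformate
Product: 7 methyl (1R,3R,4R,6R)-6-methyl-5-oxo-4-phenyl-7-oxabicyclo[4.1.0]heptane-3-carboxylate (ester trans to phenyl)
Conditions: O3, CH2Cl2/MeOH 4:1, −78 °C; Ar purge, cold concentration; then NiBr2·dme (10 mol %), dtbbpy (12 mol %), ClCO2Me (3 equiv), LiBr, DMA, RVC cathode/Zn anode, divided cell, 5 mA, 2.5 F/mol, 0 °C → rt
Reagents that add atoms: methyl chloroformate, COC(=O)Cl (ozone and methanol leave no atoms in the product)
Why: Proposed new method: ozonolysis in MeOH converts isopropenyl into the α-methoxy hydroperoxide, cathodically generated Ni(I) cleaves the O–O bond, the alkoxy radical β-scissions (losing MeOAc) to the ring radical, and this is captured by (dtbbpy)Ni(CO2Me)Cl and reductively eliminated anti to the adjacent phenyl (any cis epimer converges in step 7); closest known reactions are Fe(II)-mediated dealkenylative radical functionalisation of ozonolysis-derived hydroperoxides and Ni-catalysed reductive coupling of alkyl radical precursors with chloroformates.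

**Step 4**
Reactants: 7
Product: 8 methyl (1R,2R,5R)-5-hydroxy-4-methyl-2-phenylcyclohex-3-ene-1-carboxylate
Conditions: N2H4·H2O (2.5 equiv), AcOH (0.5 equiv), MeOH, 0 °C → rt
Reagents that add atoms: none
Why: Wharton transposition; hydrazone formation, epoxide opening and N2 loss move the alkene and leave the former epoxide C–O bond intact, so the OH stays cis to phenyl.

**Step 5**
Reactants: 8; 9 butyl vinyl ether
Product: 10 methyl (1R,2R,3S)-4-methyl-3-(2-oxoethyl)-2-phenylcyclohex-4-ene-1-carboxylate
Conditions: Pd(TFA)2 (5 mol %), bathophenanthroline, Et3N (cat.), BuOCH=CH2, 75 °C; then xylene, 160 °C, sealed tube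
Reagents that add atoms: butyl vinyl ether, C=COCCCC (vinyl C2 unit)
Why: Transfer vinylation then Claisen [3,3] rearrangement; suprafacial delivery puts the CH2CHO carbon on the face of the C–O bond, i.e. cis to phenyl, setting the third stereocentre and the final alkene position.

**Step 6**
Reactants: 10; 11 isopropyltriphenylphosphonium iodide
Product: 12 methyl (1R,2R,3S)-4-methyl-3-(3-methylbut-2-en-1-yl)-2-phenylcyclohex-4-ene-1-carboxylate
Conditions: i-PrPPh3+ I−, n-BuLi, THF, 0 °C; then 10, −78 °C → rt
Reagents that add atoms: isopropyltriphenylphosphonium iodide, CC(C)[P+](c1ccccc1)(c1ccccc1)c1ccccc1.[I-]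
Why: Wittig olefination with the non-stabilised isopropylidene ylide; the aldehyde reacts far faster than the hindered ester and no stereocentre is formed.

**Step 7**
Reactants: 12; 13 lithium hydroxide
Product: 14 (1R,2R,3S)-4-methyl-3-(3-methylbut-2-en-1-yl)-2-phenylcyclohex-4-ene-1-carboxylic acid
Conditions: LiOH, THF/MeOH/H2O, 50 °C; then pH 3
Reagents that add atoms: lithium hydroxide (water), [Li+].[OH-]
Why: Ester saponification; the α-carbon is epimerisable, but trans to phenyl (equatorial, avoiding a 1,3-diaxial clash with the pseudoaxial prenyl) is the thermodynamic configuration, so base also corrects any cis epimer.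

**Step 8**
Reactants: 14; 15 phloroglucinol
Product: 16 3,5-dihydroxyphenyl (1R,2R,3S)-4-methyl-3-(3-methylbut-2-en-1-yl)-2-phenylcyclohex-4-ene-1-carboxylate
Conditions: EDC·HCl, DMAP (cat.), phloroglucinol (5 equiv), THF, 0 °C → rt
Reagents that add atoms: phloroglucinol, Oc1cc(O)cc(O)c1
Why: Steglich-type O-acylation; an excess of the symmetric triol gives the monoester.

**Step 9**
Reactants: 16
Product: 17 target, [(1R,2R,3S)-4-methyl-3-(3-methylbut-2-en-1-yl)-2-phenylcyclohex-4-en-1-yl](2,4,6-trihydroxyphenyl)methanone
Conditions: hν (254 nm), degassed MeCN (5 mM), quartz, rt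
Reagents that add atoms: none
Why: Photo-Fries rearrangement; homolysis of the ester C(O)–O bond and in-cage recombination at ring carbon forms the aryl ketone without protecting groups, ortho and para migration give the same product for a phloroglucinol monoester, and the acyl radical keeps its α-configuration.

## Compound list

1 | (R)-(−)-carvone | CC1=CC[C@H](CC1=O)C(C)=C | starting material
2 | diphenyliodonium triflate | [O-]S(=O)(=O)C(F)(F)F.c1ccc(cc1)[I+]c1ccccc1 | starting material
3 | (5R,6R)-2-methyl-6-phenyl-5-(prop-1-en-2-yl)cyclohex-2-en-1-one | CC1=CC[C@@H](C(C)=C)[C@H](c2ccccc2)C1=O | intermediate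
4 | hydrogen peroxide | OO | starting material
5 | (1R,3R,4R,6R)-1-methyl-3-phenyl-4-(prop-1-en-2-yl)-7-oxabicyclo[4.1.0]heptan-2-one | C[C@@]12O[C@@H]1C[C@@H](C(C)=C)[C@H](c3ccccc3)C2=O | intermediate
6 | methyl chloroformate | COC(=O)Cl | starting material
7 | methyl (1R,3R,4R,6R)-6-methyl-5-oxo-4-phenyl-7-oxabicyclo[4.1.0]heptane-3-carboxylate | C[C@@]12O[C@@H]1C[C@@H](C(=O)OC)[C@H](c3ccccc3)C2=O | intermediate
8 | methyl (1R,2R,5R)-5-hydroxy-4-methyl-2-phenylcyclohex-3-ene-1-carboxylate | O[C@@H]1C[C@@H](C(=O)OC)[C@H](c2ccccc2)C=C1C | intermediate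
9 | butyl vinyl ether | C=COCCCC | starting material
10 | methyl (1R,2R,3S)-4-methyl-3-(2-oxoethyl)-2-phenylcyclohex-4-ene-1-carboxylate | O=CC[C@@H]1C(C)=CC[C@@H](C(=O)OC)[C@@H]1c1ccccc1 | intermediate
11 | isopropyltriphenylphosphonium iodide | CC(C)[P+](c1ccccc1)(c1ccccc1)c1ccccc1.[I-] | starting material
12 | methyl (1R,2R,3S)-4-methyl-3-(3-methylbut-2-en-1-yl)-2-phenylcyclohex-4-ene-1-carboxylate | CC(C)=CC[C@@H]1C(C)=CC[C@@H](C(=O)OC)[C@@H]1c1ccccc1 | intermediate
13 | lithium hydroxide | [Li+].[OH-] | starting material
14 | (1R,2R,3S)-4-methyl-3-(3-methylbut-2-en-1-yl)-2-phenylcyclohex-4-ene-1-carboxylic acid | CC(C)=CC[C@@H]1C(C)=CC[C@@H](C(=O)O)[C@@H]1c1ccccc1 | intermediate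
15 | phloroglucinol | Oc1cc(O)cc(O)c1 | starting material
16 | 3,5-dihydroxyphenyl (1R,2R,3S)-4-methyl-3-(3-methylbut-2-en-1-yl)-2-phenylcyclohex-4-ene-1-carboxylate | CC(C)=CC[C@@H]1C(C)=CC[C@@H](C(=O)Oc2cc(O)cc(O)c2)[C@@H]1c1ccccc1 | intermediate
17 | (1'R,2'S,6'R)-2-hydroxyisopanduratin A as drawn in the SMILES | CC(C)=CC[C@@H]1C(C)=CC[C@@H](C(=O)c2c(O)cc(O)cc2O)[C@@H]1c1ccccc1 | target

## Summary

Total steps: 9. Longest linear sequence: 9 (fully linear from (R)-carvone).

Steps most likely to fail, each with a fallback:

1. **Step 3 (proposed electroreductive dealkenylative methoxycarbonylation).** Risks are epoxy-ketone reduction, acylation of the hydroperoxide by the chloroformate, β-hydride loss and a 1,2-acyl shift of the β-keto radical. Fallback with known chemistry: from the same ozonolysis intermediate, Fe(II)-mediated dealkenylative alkenylation with β-nitrostyrene gives the ring–CH=CHPh compound; then O3/Me2S to the aldehyde, Pinnick oxidation and TMSCHN2 give 7.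
2. **Step 9 (photo-Fries).** Risks are low conversion from product light absorption and phenol from radical escape. Fallback: convert acid 14 to its Weinreb amide, add 2,4,6-tris(methoxymethoxy)phenyllithium (from tri-MOM phloroglucinol and n-BuLi), then remove the MOM groups with HCl/MeOH.
3. **Step 4 (Wharton).** Risks are the hindered ketone and competing hydrazide formation. Fallback: Luche reduction of 7 to the epoxy alcohol, mesylation, and reductive elimination (NaI/Zn or SmI2) to the same transposed allylic alcohol 8.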